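You asked for a quick number, and I start from a ratio: one open dimer holds two starting material but one activator, so a charge that ends as dimer asks 0.5 activator per starting material, and theta offers 0.600.

| flask | starting material | activator | remark | time |
|---|---|---|---|---|
| larch | 11 mM | 36 mM | run made earlier |  |
| alder | 53 mM | 36 mM | run made earlier |  |
| eta | 20 mM | 36.0 mM |  | 30 min |
| beta | 30 mM | 36.0 mM |  | 30 min |
| epsilon | 50 mM | 36.0 mM |  | 30 min |
| theta | 60 mM | 36.0 mM |  | 30 min |

- larch (time / min: ring / %): 1.33: 4.4; 2.00: 6.2; 3.00: 8.8; 5.00: 12.8; 10.0: 21.2; 15.0: 23.8
- alder (time / min: ring / %): 2.50: 5.8; 5.00: 8.4; 8.00: 6.2; 10.0: 8.1; 12.0: 7.8; 15.0: 7.3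

(scatter of a reading: 1 percentage point)

- percent here means starting material units held: one open dimer counts as two
- steps thought possible: starting material + activator -> activated form; activated form <-> ring; activator + ring -> over-reaction product; starting material + activated form -> open dimer
- "hardly changes" means that all values lie within two and a half points (for a concentration: within two and a half percent of the largest)

* [ring] at the end for eta, beta, epsilon, theta, in this order
* the shape of the row from first to last (rises all the way / falls, then rises / falls all the way / hardly changes / rises, then falls)

I define the activator budget, b, as the activator charged less half of the starting material charged, the activator left if the charge ends as dimer. For theta, b is 6.00 mM, and for epsilon 11.0 mM.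

I treat activated form and ring as balanced at each moment, so ring follows activated form. Making and trapping of activated form both carry starting material as a factor, so in a quasi-steady state it cancels and ring follows free activator. Alder's readings from 10.0 min on average 4.10 mM of ring, a reading with their scatter. Its activator is not among the readings, so its budget of 9.50 mM stands in, and the rough reading is ρ, ring per budget, of 0.431. That gives 4.75 mM for epsilon and 2.59 mM for theta.

Larch lies under this rule: its ring at 15.0 min is 2.62 mM, less than ρ times its budget. So I expect eta and beta to stand below the rule, and I give them no number.

Your forecast gives 3.6 mM, 3.4 mM, 2.7 mM and 2.3 mM, so the row falls all the way, on the ground that “higher charges consume more activator”. We part at the activator: at the end you hold roughly 15 mM in theta, and I hold b.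

The flasks give 3.64 mM, 3.90 mM, 3.18 mM and 2.55 mM, so the row rises, then falls, turning near 30 mM at 3.90 mM.

    starting material + activator → activated form (k = 2.44 M⁻¹ min⁻¹)
    activated form ⇌ ring (K = 0.920, k = 1.74 min⁻¹)
    activator + ring → over-reaction product (k = 0.372 M⁻¹ min⁻¹)
    starting material + activated form → open dimer (k = 9.50 M⁻¹ min⁻¹)

In eta, the relaxation half-life of activated form and ring by their interconversion alone, both ways together, is 0.191 min, short against 30 min. At the end, activator stands at 6.75 mM in theta against b of 6.00 mM, and at 9.46 mM in epsilon against 11.0 mM, where ring stands at 3.18 mM against the reckoned 4.75 mM. In eta, activation of starting material had 85% of its turnover up to the asked time behind it at 15.0 min, with ring at 17.6% of the charge, and by 30.0 min starting material in eta had gone from 23.5% to 5.84% and ring stood at 18.2%.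

All runs stem from a simulated flask with constants of no real substance, and the scatter is random.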